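**Plan**
- Retrosynthesis: the 5-O–CH3 bond is cut last (target 15 ⇐ 5-hydroxy quinone methide 14 ⇐ leuco triol 13 ⇐ trimethyl ether lactone 12). The benzo ring of 12 is then cut at C3a–C4 and C7–C7a.
- Enabling feature (benzofuran numbering): the C4(Ph)–C5(O)–C6(O)–C7(Ph) edge of the carbocycle is mirror-symmetric while both oxygens are methyl ethers, and C3a/C7a are the enol-ether carbon pair of the five-membered lactone ring. The edge is therefore 3,4-dimethoxy-2,5-diphenylthiophene 1,1-dioxide 4 minus SO2, and the rest is the 3-aryl-2-silyloxyfuran 8.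
- 4 is cut at C2–C3 and C4–C5 (dibenzyl sulfone + diethyl oxalate); 8 is cut at the aryl–C3 bond (Suzuki–Miyaura) and at O–Si.
- Forward: the sulfone ring (steps 1–2) and the furan (steps 3–4) are made separately; step 5 fuses the six-membered carbocycle onto the furan 4,5-bond; steps 6–9 aromatize, unmask the lactone, demethylate, oxidize to the quinone methide and methylate O5.
- Stereochemistry: the target has no stereocentre. The cis ring fusion of 10 comes from suprafacial addition to the furan and is erased in step 6; the racemic C3 centre of 12 and 13 is erased in step 8.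

Key step: step 5

Remark: all chiral intermediates (9, 10, 12, 13 and the fallback compounds) are racemic; because the target is achiral no absolute control is sought.

**Step 1**
Reactants: 1 dibenzyl sulfone; 2 diethyl oxalate
Product: 3 3,4-dihydroxy-2,5-diphenylthiophene 1,1-dioxide
Conditions: NaOEt (2.2 equiv), EtOH, reflux; then aq. HCl
Reagents that add atoms: none
Why: Hinsberg-type double Claisen condensation, in which each sulfonyl-activated benzylic CH2 is acylated by one ester group of the oxalate and the ring is drawn off as the doubly deprotonated bis-enol, which drives the equilibrium.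

**Step 2**
Reactants: 3 3,4-dihydroxy-2,5-diphenylthiophene 1,1-dioxide
Product: 4 3,4-dimethoxy-2,5-diphenylthiophene 1,1-dioxide
Conditions: Me2SO4 (2.5 equiv), K2CO3, acetone, reflux
Reagents that add atoms: dimethyl sulfate, COS(=O)(=O)OC
Why: Williamson-type O-alkylation of the two strongly acidic enol hydroxyls with a hard methylating agent, C-methylation being disfavoured because it would create a quaternary carbon between phenyl and sulfonyl and break the diene conjugation.

**Step 3**
Reactants: 5 3-bromofuran-2(5H)-one; 6 4-methoxyphenylboronic acid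
Product: 7 3-(4-methoxyphenyl)furan-2(5H)-one
Conditions: Pd(PPh3)4 (cat.), NaHCO3, DME/H2O, 80 °C
Reagents that add atoms: none
Why: Suzuki–Miyaura coupling, the α-bromo enoate C–Br bond adding readily to zerovalent palladium while the hydrogencarbonate base is mild enough to leave the butenolide closed.

**Step 4**
Reactants: 7 3-(4-methoxyphenyl)furan-2(5H)-one
Product: 8 triisopropyl{[3-(4-methoxyphenyl)furan-2-yl]oxy}silane
Conditions: TIPSOTf, Et3N, CH2Cl2, 0 °C
Reagents that add atoms: triisopropylsilyl trifluoromethanesulfonate, CC(C)[Si](OS(=O)(=O)C(F)(F)F)(C(C)C)C(C)C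
Why: Soft enolization (O-silylation of the lactone carbonyl and removal of a C5 proton by the amine), the standard conversion of a butenolide into an aromatic 2-silyloxyfuran.

**Step 5**
Reactants: 4 3,4-dimethoxy-2,5-diphenylthiophene 1,1-dioxide; 8 triisopropyl{[3-(4-methoxyphenyl)furan-2-yl]oxy}silane
Product: 10 cis-5,6-dimethoxy-3-(4-methoxyphenyl)-4,7-diphenyl-2-[(triisopropylsilyl)oxy]-3a,7a-dihydrobenzofuran (racemic), via 4,7-epithio cycloadduct 9 (not isolated)
Conditions: 8 (1.5 equiv), 2,6-di-tert-butylpyridine (cat.), PhMe, 110 °C, Ar sweep; crude 10 taken on at once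
Reagents that add atoms: none
Why: Proposed new method: 4 is a non-aromatic, s-cis-locked diene with a low LUMO and the 4,5-bond of 8 is a very electron-rich enol ether, so a concerted but asynchronous inverse-electron-demand [4+2] addition is expected (furan C5, the most nucleophilic carbon, bonding in advance to a phenyl-bearing diene terminus), after which the 7-thiabicyclo[2.2.1]heptene dioxide 9 loses SO2 by cheletropic extrusion at the reaction temperature. The closest known reaction type is the Diels–Alder/SO2-extrusion sequence of substituted thiophene 1,1-dioxides with enol ethers, enamines, furans and benzofurans; a 2-silyloxyfuran has not been used as the 2π partner. The six-membered carbocycle is closed by the intermolecular cycloaddition itself, C3a–C4 and C7–C7a forming in one suprafacial–suprafacial event, and the extrusion merely unveils it as a cyclohexa-1,3-diene. C3a and C7a come out cis because both bonds are made on the same face of the planar furan 4,5-bond, endo or exo approach being irrelevant once the sulfur bridge has left. Periselectivity rests on 4, whose two C=C bonds are tetrasubstituted and deactivated as 2π or Michael partners by their β-methoxy groups so that only its C2/C5 termini react, site selectivity rests on 8, whose 2,3-bond is tetrasubstituted (aryl, silyloxy) while the 4,5-bond carries only hydrogens, and no regiochemistry arises because 4 is C2v-symmetric. The hindered base and the argon sweep remove SO2 and traces of acid, which would otherwise desilylate 8 or expel the C7a oxygen from 10.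

**Step 6**
Reactants: 10 cis-5,6-dimethoxy-3-(4-methoxyphenyl)-4,7-diphenyl-2-[(triisopropylsilyl)oxy]-3a,7a-dihydrobenzofuran
Product: 12 5,6-dimethoxy-3-(4-methoxyphenyl)-4,7-diphenylbenzofuran-2(3H)-one (racemic at C3), via 2-silyloxybenzofuran 11 (not isolated)
Conditions: DDQ (1.05 equiv), 2,6-di-tert-butylpyridine, CH2Cl2, −20 → 0 °C; then TBAF, AcOH, THF, 0 °C
Reagents that add atoms: none
Why: DDQ dehydrogenation (hydride abstraction from a ring-fusion C–H stabilized by the ketene acetal or the ring oxygen, then proton loss, as with silyl enol ethers and dihydroarenes) removes the two cis hydrogens under non-acidic conditions so that the C7a–O bond is kept, and buffered fluoride then cleaves the O–Si bond with protonation at C3 to give the benzofuranone.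

**Step 7**
Reactants: 12 5,6-dimethoxy-3-(4-methoxyphenyl)-4,7-diphenylbenzofuran-2(3H)-one
Product: 13 5,6-dihydroxy-3-(4-hydroxyphenyl)-4,7-diphenylbenzofuran-2(3H)-one (racemic at C3; kept under argon)
Conditions: BBr3 (excess), CH2Cl2, −78 °C → rt; then H2O, under Ar
Reagents that add atoms: none
Why: Lewis-acid cleavage of aryl methyl ethers with BBr3 (bromide attack on the methyl group of each boron-complexed ether) should remove all three methyl groups, while the five-membered aryl lactone survives or recloses on work-up.

**Step 8**
Reactants: 13 5,6-dihydroxy-3-(4-hydroxyphenyl)-4,7-diphenylbenzofuran-2(3H)-one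
Product: 14 5-hydroxy-3-(4-hydroxyphenyl)-4,7-diphenylbenzofuran-2,6-dione (xylerythrin)
Conditions: DDQ (1.0 equiv), THF, 0 °C → rt
Reagents that add atoms: none
Why: Quinone-methide formation by dehydrogenation of a para-hydroxybenzylic C–H (directly, or through the 5,6-ortho-quinone, which tautomerizes by a C3-to-O5 hydrogen shift) gives the fully conjugated pigment and removes the last stereocentre, one equivalent of oxidant stopping at this oxidation level.

**Step 9**
Reactants: 14 5-hydroxy-3-(4-hydroxyphenyl)-4,7-diphenylbenzofuran-2,6-dione
Product: 15 3-(4-hydroxyphenyl)-5-methoxy-4,7-diphenylbenzofuran-2,6-dione (target, CNP0282683.0)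
Conditions: CH2N2 (1.0 equiv, titrated ethereal solution), THF, −40 → 0 °C
Reagents that add atoms: diazomethane, C=[N+]=[N-]
Why: O-Methylation with diazomethane is limited by proton transfer and should therefore take place first at the most acidic hydroxyl, the 5-OH (an enolized 1,2-dione that is also a doubly vinylogous acid of the lactone carbonyl), leaving the less acidic phenol free when one equivalent is used cold in a non-hydroxylic solvent.

**Compound list**
1 | dibenzyl sulfone | O=S(=O)(Cc1ccccc1)Cc1ccccc1 | starting material
2 | diethyl oxalate | CCOC(=O)C(=O)OCC | starting material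
3 | 3,4-dihydroxy-2,5-diphenylthiophene 1,1-dioxide | OC1=C(c2ccccc2)S(=O)(=O)C(c2ccccc2)=C1O | intermediate
4 | 3,4-dimethoxy-2,5-diphenylthiophene 1,1-dioxide | COC1=C(c2ccccc2)S(=O)(=O)C(c2ccccc2)=C1OC | intermediate
5 | 3-bromofuran-2(5H)-one | O=C1OCC=C1Br | starting material
6 | 4-methoxyphenylboronic acid | COc1ccc(B(O)O)cc1 | starting material
7 | 3-(4-methoxyphenyl)furan-2(5H)-one | COc1ccc(cc1)C1=CCOC1=O | intermediate
8 | triisopropyl{[3-(4-methoxyphenyl)furan-2-yl]oxy}silane | COc1ccc(cc1)-c1ccoc1O[Si](C(C)C)(C(C)C)C(C)C | intermediate
9 | 5,6-dimethoxy-3-(4-methoxyphenyl)-4,7-diphenyl-2-[(triisopropylsilyl)oxy]-3a,4,7,7a-tetrahydro-4,7-epithiobenzofuran 8,8-dioxide (racemic, cis-fused; endo adduct drawn, the exo adduct would lead to the same 10) | COC1=C(OC)[C@@]2(c3ccccc3)[C@H]4OC(O[Si](C(C)C)(C(C)C)C(C)C)=C(c5ccc(OC)cc5)[C@H]4[C@]1(c6ccccc6)S2(=O)=O | intermediate (not isolated)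
10 | cis-5,6-dimethoxy-3-(4-methoxyphenyl)-4,7-diphenyl-2-[(triisopropylsilyl)oxy]-3a,7a-dihydrobenzofuran (racemic, one enantiomer drawn) | COC1=C(c2ccccc2)[C@@H]2C(c3ccc(OC)cc3)=C(O[Si](C(C)C)(C(C)C)C(C)C)O[C@@H]2C(c2ccccc2)=C1OC | intermediate
11 | {[5,6-dimethoxy-3-(4-methoxyphenyl)-4,7-diphenylbenzofuran-2-yl]oxy}triisopropylsilane | COc1ccc(cc1)-c1c(O[Si](C(C)C)(C(C)C)C(C)C)oc2c(-c3ccccc3)c(OC)c(OC)c(-c3ccccc3)c12 | intermediate (not isolated)
12 | 5,6-dimethoxy-3-(4-methoxyphenyl)-4,7-diphenylbenzofuran-2(3H)-one (racemic, one enantiomer drawn) | COc1ccc(cc1)[C@@H]1C(=O)Oc2c(-c3ccccc3)c(OC)c(OC)c(-c3ccccc3)c12 | intermediate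
13 | 5,6-dihydroxy-3-(4-hydroxyphenyl)-4,7-diphenylbenzofuran-2(3H)-one (racemic, one enantiomer drawn) | O=C1Oc2c(-c3ccccc3)c(O)c(O)c(-c3ccccc3)c2[C@@H]1c1ccc(O)cc1 | intermediate
14 | 5-hydroxy-3-(4-hydroxyphenyl)-4,7-diphenylbenzofuran-2,6-dione (xylerythrin) | OC1=C(c2ccccc2)C2=C(c3ccc(O)cc3)C(=O)OC2=C(c2ccccc2)C1=O | intermediate
15 | 3-(4-hydroxyphenyl)-5-methoxy-4,7-diphenylbenzofuran-2,6-dione | COC1=C(c2ccccc2)C2=C(c3ccc(O)cc3)C(=O)OC2=C(c2ccccc2)C1=O | target

**Step count**
Total: 9 steps. Longest linear sequence: 7 steps (1, 2, 5, 6, 7, 8, 9; the furan branch 3, 4, 5–9 is equally long).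

**Steps most likely to fail**

Step 5 (Proposed new method). The cycloaddition may be too slow, because the methoxy groups raise the diene LUMO and the phenyl termini hinder it. Desilylation of 8 by SO2-derived acid, or a stepwise vinylogous Mukaiyama–Michael addition through furan C5 that never closes the ring, could then overtake it. The fallback uses only known reaction types, sets out from 4 and returns at 12. Heating 4 in neat vinylene carbonate (160 °C, sealed tube), a thiophene dioxide Diels–Alder addition to a simple alkene with loss of SO2, should give meso-cis-5,6-dimethoxy-4,7-diphenyl-3a,7a-dihydro-1,3-benzodioxol-2-one F1. Acid-catalysed aromatization of this dihydroarene diol derivative (cat. TsOH, PhMe, 80 °C, loss of CO2) should give 3,4-dimethoxy-2,5-diphenylphenol F2. Friedel–Crafts hydroxyalkylation and lactonization of F2 with 4-methoxymandelic acid (BF3·OEt2, ClCH2CH2Cl, 80 °C), the established route from phenols and mandelic acids to 3-arylbenzofuran-2(3H)-ones, should alkylate the only free ring position (ortho to OH, para to OMe) and close the lactone to 12.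

Step 6. Ionization of the allylic C7a–O bond before the hydrogens are removed would aromatize the ring by loss of the lactone oxygen, and the electron-rich benzofuran 11 could be oxidized further. The fallback replaces hydride abstraction by halogenation–dehydrohalogenation under base throughout; it sets out from 10 and returns at 12. NBS (THF, −78 °C) should brominate the ketene-acetal carbon C3 from the convex face to give cis-fused 3-bromo-5,6-dimethoxy-3-(4-methoxyphenyl)-4,7-diphenyl-3a,7a-dihydrobenzofuran-2(3H)-one F3. Et3N (CH2Cl2, 0 °C → rt) should then remove HBr by an ionization-assisted elimination helped by the 4-methoxyphenyl group, giving 5,6-dimethoxy-3-(4-methoxyphenyl)-4,7-diphenylbenzofuran-2(7aH)-one F4. Under the same base F4 should shift its C7a hydrogen to C3 through the aromatic 2-oxidobenzofuran enolate and arrive at 12.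

Step 9. Discrimination between the 5-hydroxyl and the phenolic hydroxyl, which is also acidified through the quinone methide, may be incomplete and give mixtures of mono- and dimethyl ethers. The fallback sets out from 14 and ends at 15 without a new intermediate. It uses acid-catalysed etherification with methanol (MeOH, cat. TsOH, 50 °C), the addition–elimination by which hydroxyquinones and enolized 1,2-diones exchange OH for OMe. Methanol acts as nucleophile at C5, and a phenolic hydroxyl cannot react by this mechanism.

**Further compounds**
F1 | step 5 | meso-cis-5,6-dimethoxy-4,7-diphenyl-3a,7a-dihydro-1,3-benzodioxol-2-one | COC1=C(c2ccccc2)[C@@H]2OC(=O)O[C@@H]2C(c2ccccc2)=C1OC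
F2 | step 5 | 3,4-dimethoxy-2,5-diphenylphenol | Oc1cc(-c2ccccc2)c(OC)c(OC)c1-c1ccccc1
F3 | step 6 | cis-fused 3-bromo-5,6-dimethoxy-3-(4-methoxyphenyl)-4,7-diphenyl-3a,7a-dihydrobenzofuran-2(3H)-one (bromine cis to H-3a; racemic, one enantiomer drawn) | COc1ccc(cc1)[C@]1(Br)C(=O)O[C@@H]2C(c3ccccc3)=C(OC)C(OC)=C(c3ccccc3)[C@H]12
F4 | step 6 | 5,6-dimethoxy-3-(4-methoxyphenyl)-4,7-diphenylbenzofuran-2(7aH)-one (racemic, one enantiomer drawn) | COc1ccc(cc1)C1=C2C(c3ccccc3)=C(OC)C(OC)=C(c3ccccc3)[C@H]2OC1=O
F0 | step 9 | none | none
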